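**Assumptions (stated once):**
- (i) The (R)-diarylprolinol catalyst gives the (3R) centre. The (S)-catalyst gives the (2R) adduct from propanal and nitrostyrene. Transferring that enamine facial bias to the aryl-acetaldehyde enamine, and allowing for the change in CIP priorities, the (R)-catalyst gives (R) at the carbon that becomes C3.
- (ii) Only the MOM group ortho to the aldehyde is removed in Step 4, because it is chelated.
- (iii) Simple reagents that leave no atoms in the product (bases, Lewis acids, NaBH4, PPTS, benzoic acid, Et3SiH as an H source) are named in the conditions and not numbered.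

## Retrosynthetic overview
- Kanzonol X is (3R)-8,3'-diprenyl-7,2',4'-trihydroxyisoflavan. It comes from ionic reduction of a cis-fused benzofuro[2,3-b]chromene acetal, which opens the temporary dihydrofuran ring and removes the acetal stereocentre.
- The acetal forms in one operation from an ortho-quinone methide (from a 2-hydroxybenzyl alcohol) and a masked 2-hydroxyarylacetaldehyde. Enamine catalysis sets C3, and the pyran ring (O1) and dihydrobenzofuran ring (O2') close in the same pot.
- Both aromatic halves are 2-prenylresorcinol units (2-O, 3-prenyl, 4-OMOM), so both come from one aldehyde. That aldehyde is made from resorcinol by bis-MOM protection, C2 lithiation/prenylation, and C4 formylation.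
- Ring order: both benzene rings are already present, pyran and dihydrofuran form together in the key step, and the dihydrofuran is then opened.

## Route

**Step 1**
Reactants: 1 resorcinol; 2 chloromethyl methyl ether (MOMCl)
Product: 3 1,3-bis(methoxymethoxy)benzene
Conditions: NaH (2.4 equiv), THF/DMF, 0 °C; then MOMCl (2.3 equiv), 0 °C → rt
Reagents that add atoms: MOMCl, COCCl
Why: Double Williamson-type O-alkylation gives the MOM ethers that direct lithiation.

**Step 2**
Reactants: 3; 4 prenyl bromide
Product: 5 2-prenyl-1,3-bis(methoxymethoxy)benzene
Conditions: n-BuLi, THF, 0 °C, 1 h; then CuI (10 mol%), 4, −78 °C → rt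
Reagents that add atoms: prenyl bromide, CC(C)=CCBr
Why: Directed ortho-metalation occurs at C2, between the two OMOM groups, and Cu(I)-catalysed SN2 alkylation gives the normal prenyl group rather than the SN2′ (reverse-prenyl) product.

**Step 3**
Reactants: 5; 6 DMF
Product: 7 2,4-bis(methoxymethoxy)-3-prenylbenzaldehyde
Conditions: n-BuLi/TMEDA (1.5 equiv), Et2O, 0 °C → rt, 2 h; then DMF (3 equiv), −78 °C → rt
Reagents that add atoms: DMF, CN(C)C=O
Why: The OMOM groups direct lithiation to C4/C6, which are equivalent, and DMF quench (Bouveault formylation) places the CHO ortho to one OMOM and para to the other.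

**Step 4**
Reactants: 7
Product: 8 2-hydroxy-4-(methoxymethoxy)-3-prenylbenzaldehyde
Conditions: ZnBr2 (1.5 equiv), n-PrSH (5 equiv), CH2Cl2, 0 °C, 1 h
Reagents that add atoms: none
Why: In this chelation-assisted MOM cleavage, Zn binds the aldehyde oxygen and the adjacent OMOM oxygen so that only the ortho MOM is removed, and the thiol traps the MOM cation and protects the prenyl alkene.

**Step 5**
Reactants: 8
Product: 9 [2-hydroxy-4-(methoxymethoxy)-3-prenylphenyl]methanol
Conditions: NaBH4 (1.5 equiv), MeOH/THF, 0 °C, 30 min; pH 7 work-up; use immediately
Reagents that add atoms: none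
Why: Chemoselective borohydride reduction of the aldehyde gives the ortho-quinone methide precursor, and the para-OMOM group makes the benzylic position easy to ionise.

**Step 6**
Reactants: 8; 10 (methoxymethyl)triphenylphosphonium chloride
Product: 11 (±)-2-methoxy-6-(methoxymethoxy)-7-prenyl-2,3-dihydrobenzofuran
Conditions: 10 (3 equiv), KOt-Bu (3 equiv), THF, 0 °C → rt; then PPTS (10 mol%), CH2Cl2, rt (one pot)
Reagents that add atoms: (methoxymethyl)triphenylphosphonium chloride, COC[P+](c1ccccc1)(c1ccccc1)c1ccccc1.[Cl-]
Why: Wittig methoxymethylenation adds one carbon to give the 2-hydroxystyryl enol ether, and mild acid closes it by intramolecular hydroalkoxylation to a bench-stable cyclic methyl acetal that masks the unstable 2-hydroxyarylacetaldehyde.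

**Step 7 (key step)**
Reactants: 9 [2-hydroxy-4-(methoxymethoxy)-3-prenylphenyl]methanol; 11 (±)-2-methoxy-6-(methoxymethoxy)-7-prenyl-2,3-dihydrobenzofuran
Product: 13 cis-fused benzofuro[2,3-b]chromene acetal, (3R)-configured at the isoflavan C3, with 7-OMOM, 4'-OMOM and both prenyl groups
Conditions: 9 (1.0 equiv, by syringe pump over 8 h) added to 11 (1.5 equiv), 12 (R)-diphenylprolinol TMS ether (20 mol%), benzoic acid (20 mol%), toluene (0.05 M), 50 °C, 24 h
Reagents that add atoms: none (water and MeOH are lost)
Why: Proposed new method: acid converts 9 to an ortho-quinone methide, and the amine transacetalises 11 to the ring-opened (E)-arylacetaldehyde enamine, whose α-carbon adds to the quinone-methide CH2 with the (R)-catalyst shielding one enamine face to set C3. The A-ring phenol then adds to the iminium carbon (6-exo) to form the pyran N,O-acetal, loss of the amine gives the chromanyl oxocarbenium, and the liberated 2'-OH traps it to give the cis-fused acetal, whose C2 configuration is dictated by C3 because only the cis 5/6 fusion is feasible. The closest known reactions are the enamine-catalysed formal [4+2] of in situ ortho-quinone methides with aldehydes and acid-mediated cyclic acetal formation from 2-hydroxyarylacetaldehydes, and the pyran and dihydrofuran rings form in this single operation.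

**Step 8**
Reactants: 13
Product: 14 (3R)-7,4'-bis(methoxymethoxy)-8,3'-diprenylisoflavan-2'-ol
Conditions: Et3SiH (3 equiv), BF3·OEt2 (2 equiv), CH2Cl2, −78 → −40 °C, 1 h; NaHCO3 quench
Reagents that add atoms: none (Et3SiH supplies only H)
Why: Ionic hydrogenation of the acetal. Cleaving the C2–O2' bond opens the five-membered ring and gives the less strained six-membered chromanyl oxocarbenium, which Et3SiH reduces to the C2 methylene while freeing the 2'-OH. The acetal stereocentre is destroyed and C3 is untouched, and the cold, hydride-rich medium limits deprotonation of the cation at C3, which would racemise it.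

**Step 9**
Reactants: 14
Product: 15 Kanzonol X
Conditions: ZnBr2 (3 equiv), n-PrSH (10 equiv), CH2Cl2, 0 °C → rt, 3 h
Reagents that add atoms: none
Why: Mild Lewis-acid/thiol MOM removal frees both phenols without acid-promoted cyclisation of the o-prenylphenols and without hydrogenolysis, which would reduce the prenyl alkenes.

## Compound list
1 | resorcinol | Oc1cccc(O)c1 | starting material
2 | chloromethyl methyl ether (MOMCl) | COCCl | starting material (reagent)
3 | 1,3-bis(methoxymethoxy)benzene | COCOc1cccc(OCOC)c1 | intermediate
4 | prenyl bromide | CC(C)=CCBr | starting material (reagent)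
5 | 2-prenyl-1,3-bis(methoxymethoxy)benzene | COCOc1cccc(OCOC)c1CC=C(C)C | intermediate
6 | N,N-dimethylformamide | CN(C)C=O | starting material (reagent)
7 | 2,4-bis(methoxymethoxy)-3-prenylbenzaldehyde | CC(C)=CCc1c(OCOC)ccc(C=O)c1OCOC | intermediate
8 | 2-hydroxy-4-(methoxymethoxy)-3-prenylbenzaldehyde | CC(C)=CCc1c(OCOC)ccc(C=O)c1O | intermediate
9 | [2-hydroxy-4-(methoxymethoxy)-3-prenylphenyl]methanol | CC(C)=CCc1c(OCOC)ccc(CO)c1O | intermediate
10 | (methoxymethyl)triphenylphosphonium chloride | COC[P+](c1ccccc1)(c1ccccc1)c1ccccc1.[Cl-] | starting material (reagent)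
11 | (±)-2-methoxy-6-(methoxymethoxy)-7-prenyl-2,3-dihydrobenzofuran | COC1Cc2ccc(OCOC)c(CC=C(C)C)c2O1 | intermediate
12 | (R)-α,α-diphenylprolinol trimethylsilyl ether (organocatalyst) | C[Si](C)(C)OC(c1ccccc1)(c1ccccc1)[C@H]1CCCN1 | starting material (catalyst)
13 | cis-fused benzofuro[2,3-b]chromene acetal, C3 = R | COCOc1ccc2c(c1CC=C(C)C)O[C@H]3Oc4c(CC=C(C)C)c(OCOC)ccc4[C@H]3C2 | intermediate
14 | (3R)-7,4'-bis(methoxymethoxy)-8,3'-diprenylisoflavan-2'-ol | CC(C)=CCc1c(OCOC)ccc([C@@H]2COc3c(ccc(OCOC)c3CC=C(C)C)C2)c1O | intermediate
15 | Kanzonol X, (3R)-8,3'-diprenyl-7,2',4'-trihydroxyisoflavan | CC(C)=CCc1c(O)ccc([C@@H]2COc3c(ccc(O)c3CC=C(C)C)C2)c1O | target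

## Totals
Total steps: 9. Longest linear sequence: 8 (1 → 3 → 5 → 7 → 8 → 11 → 13 → 14 → 15).

## Three steps most likely to fail
1. **Step 7 (key cascade).** The risks are ortho-quinone methide oligomerisation, low ee from re-enolisation of the iminium, and Friedel–Crafts attack on the resorcinol rings.
   - Fallback (different approach): an Evans auxiliary route.
   - Oxidise 11 to the benzofuran-2(3H)-one (hydrolysis to the lactol, then PCC).
   - Open the lactone with the lithium salt of 4-benzyloxazolidinone (the enantiomer that delivers 3R) and MOM-protect the liberated 2'-phenol.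
   - Alkylate the imide enolate with the benzylic bromide made from the TBS ether of 9 (CBr4/PPh3).
   - Remove the auxiliary with LiBH4, desilylate selectively (TBAF), and close the pyran by intramolecular Mitsunobu etherification.
   - Finish with ZnBr2/n-PrSH.
2. **Step 8.** The acetal could ionise at the other C–O bond, giving a 3-(2-hydroxybenzyl)dihydrobenzofuran, and the cation could lose the C3 proton and racemise, or the prenyl alkenes or MOM groups could be attacked.
   - Fallback (different approach): use the 2'-O-TBS ether of the arylacetaldehyde in the enamine/ortho-quinone methide formal [4+2] to give the 2-hydroxychroman lactol with only one ring formed.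
   - Et3SiH/BF3 reduction of this lactol can then only give the chroman.
   - TBAF and ZnBr2/n-PrSH then give Kanzonol X.
3. **Step 3.** n-BuLi may deprotonate the allylic-benzylic prenyl CH2 instead of ring C4–H.
   - Fallback (different approach): remove the MOM groups of 5 (ZnBr2/n-PrSH) to give 2-prenylresorcinol.
   - Formylate at C4 under Vilsmeier conditions (POCl3/DMF, 0 °C) to give 2,4-dihydroxy-3-prenylbenzaldehyde.
   - Protect the more acidic 4-OH regioselectively as its MOM ether (MOMCl, i-Pr2NEt). This gives 8 directly and bypasses steps 3 and 4.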